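The synthesis cuts the central single bond C2'–C3' of the dienyl chain (C1'–C6', with C1' on chroman C2). The key step exploits the (3'Z)-trisubstituted alkene C3'=C4'(CH3): C5', which leads to the cyclohexene ring, and C2' are cis, the signature of a syn-carbocupration of propyne. In one flask the Grignard reagent of the cyclohexenylethyl bromide is cuprated and added across propyne, and the resulting (Z)-alkenylcopper is coupled under Pd(PPh3)4/ZnBr2 with an (R,E)-2-(2-iodovinyl)-2-methylchroman. The precursors are thus an alkyl bromide, propyne and a vinyl iodide whose quaternary C2 comes from an enantioselective Wacker-type cyclisation.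

Key step: step 10

Assumption: (R,R)-Bn-BOXAX is taken to be the ligand enantiomer that gives the (R)-configured chroman in step 5; if the sense of induction is the opposite, its mirror image is used and nothing else changes.

Step 1
Reactants: 1 2,5-dihydroxybenzaldehyde
Product: 2 5-[(tert-butyldimethylsilyl)oxy]-2-hydroxybenzaldehyde
Conditions: TBSCl (1.05 equiv), imidazole, CH2Cl2, 0 °C
Reagents that add atoms: tert-butyldimethylsilyl chloride, CC(C)(C)[Si](C)(C)Cl
Why: Regioselective silyl ether formation; the 2-hydroxyl is held in a hydrogen bond to the aldehyde, so the free 5-hydroxyl should react first.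

Step 2
Reactants: 2 5-[(tert-butyldimethylsilyl)oxy]-2-hydroxybenzaldehyde
Product: 3 (E)-4-{5-[(tert-butyldimethylsilyl)oxy]-2-hydroxyphenyl}but-3-en-2-one
Conditions: Ph3P=CHC(O)CH3, toluene, 80 °C
Reagents that add atoms: (acetylmethylene)triphenylphosphorane, CC(=O)C=P(c1ccccc1)(c1ccccc1)c1ccccc1
Why: Wittig olefination with a stabilised ylide should give the (E)-enone under neutral conditions that leave the free phenol and the aryl silyl ether untouched.

Step 3
Reactants: 3 (E)-4-{5-[(tert-butyldimethylsilyl)oxy]-2-hydroxyphenyl}but-3-en-2-one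
Product: 4 4-{5-[(tert-butyldimethylsilyl)oxy]-2-hydroxyphenyl}butan-2-one
Conditions: H2 (1 atm), Pd/C, EtOAc, rt
Reagents that add atoms: none
Why: Catalytic hydrogenation should saturate the conjugated C=C bond much faster than the ketone or the arene, giving the ketone (in equilibrium with its cyclic hemiketal).

Step 4
Reactants: 4 4-{5-[(tert-butyldimethylsilyl)oxy]-2-hydroxyphenyl}butan-2-one
Product: 5 4-[(tert-butyldimethylsilyl)oxy]-2-(3-methylpent-3-en-1-yl)phenol (E/Z mixture)
Conditions: EtPPh3Br (3 equiv), NaHMDS (3 equiv), THF, 0 °C → rt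
Reagents that add atoms: ethyltriphenylphosphonium bromide, CC[P+](c1ccccc1)(c1ccccc1)c1ccccc1.[Br-]
Why: Wittig olefination with the non-stabilised ethylidene ylide, used in excess because the first equivalent deprotonates the phenol, should convert the methyl ketone into the trisubstituted alkene; the E/Z mixture is carried on because both isomers are expected to converge on the same vinylchroman in step 5.

Step 5
Reactants: 5 4-[(tert-butyldimethylsilyl)oxy]-2-(3-methylpent-3-en-1-yl)phenol (E/Z mixture)
Product: 6 (R)-tert-butyldimethyl[(2-methyl-2-vinylchroman-6-yl)oxy]silane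
Conditions: Pd(OCOCF3)2 (10 mol%), (R,R)-Bn-BOXAX (20 mol%), p-benzoquinone (4 equiv), MeOH, rt
Reagents that add atoms: none
Why: Enantioselective Wacker-type oxidative cyclisation: ligand-bound divalent palladium activates one alkene face, the phenol oxygen adds to the methyl-bearing carbon in a 6-exo-trig closure and β-hydride elimination into the terminal methyl unveils the vinyl group, the twofold-symmetric bis(oxazoline) ligand setting the quaternary C2 as (R) while benzoquinone reoxidises zerovalent palladium.

Step 6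
Reactants: 6 (R)-tert-butyldimethyl[(2-methyl-2-vinylchroman-6-yl)oxy]silane
Product: 7 (R)-6-[(tert-butyldimethylsilyl)oxy]-2-methylchroman-2-carbaldehyde
Conditions: OsO4 (2 mol%), NaIO4 (4 equiv), 2,6-lutidine, dioxane/H2O, rt
Reagents that add atoms: sodium periodate, [Na+].[O-]I(=O)(=O)=O
Why: Lemieux–Johnson oxidative cleavage (osmium-catalysed dihydroxylation, then periodate glycol cleavage) should turn the vinyl group into the non-enolisable aldehyde without touching C2, the lutidine buffer sparing the silyl ether and the electron-rich arene.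

Step 7
Reactants: 7 (R)-6-[(tert-butyldimethylsilyl)oxy]-2-methylchroman-2-carbaldehyde
Product: 8 tert-butyl({(R)-2-[(E)-2-iodovinyl]-2-methylchroman-6-yl}oxy)dimethylsilane
Conditions: CrCl2 (8 equiv), CHI3 (2.5 equiv), THF/dioxane, 0 °C → rt
Reagents that add atoms: iodoform, IC(I)I
Why: Takai olefination: the geminal dichromium reagent from iodoform adds to the aldehyde and elimination should give the (E)-iodoalkene, the selectivity being reinforced by the bulky quaternary C2.

Step 8
Reactants: 9 2-(2,6,6-trimethylcyclohex-1-en-1-yl)acetaldehyde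
Product: 10 2-(2,6,6-trimethylcyclohex-1-en-1-yl)ethan-1-ol
Conditions: NaBH4, MeOH, 0 °C
Reagents that add atoms: none
Why: Borohydride reduction of the aldehyde to the primary alcohol; the tetrasubstituted ring alkene is inert.

Step 9
Reactants: 10 2-(2,6,6-trimethylcyclohex-1-en-1-yl)ethan-1-ol
Product: 11 2-(2-bromoethyl)-1,3,3-trimethylcyclohex-1-ene
Conditions: CBr4, PPh3, CH2Cl2, 0 °C
Reagents that add atoms: carbon tetrabromide, BrC(Br)(Br)Br
Why: Appel bromination should convert the primary alcohol into the bromide by SN2 displacement of the oxyphosphonium group under neutral conditions.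

Step 10
Reactants: 11 2-(2-bromoethyl)-1,3,3-trimethylcyclohex-1-ene (2 equiv), 8 tert-butyl({(R)-2-[(E)-2-iodovinyl]-2-methylchroman-6-yl}oxy)dimethylsilane
Product: 16 tert-butyldimethyl({(R)-2-methyl-2-[(1E,3Z)-4-methyl-6-(2,6,6-trimethylcyclohex-1-en-1-yl)hexa-1,3-dien-1-yl]chroman-6-yl}oxy)silane, via Grignard reagent 12 (not isolated), via alkylcopper 13 (not isolated), via alkenylcopper 14 (not isolated), via alkenylzinc bromide 15 (not isolated)
Conditions: Mg, Et2O, reflux; CuBr·SMe2, Et2O/Me2S, −45 °C; propyne, −25 °C, then excess purged; ZnBr2, THF, −20 °C; 8, Pd(PPh3)4 (5 mol%), −20 °C → rt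
Reagents that add atoms: propyne, CC#C
Why: Magnesium insertion into 11 and transmetalation with CuBr·SMe2 give the primary alkylcopper 13, which adds across propyne in a Normant syn-carbocupration: the alkyl group goes to the internal alkyne carbon and copper to the terminal one on the same face, so C5' and the future C2' end up cis and the (3'Z) geometry of C3'=C4'(CH3) is fixed in alkenylcopper 14. Transmetalation to zinc (15) and a Negishi-type cycle on Pd(PPh3)4 (oxidative addition of zerovalent palladium into the C–I bond of 8, alkenyl transfer from zinc to divalent palladium, reductive elimination) should then form the C2'–C3' bond with retention at both alkenes; the closest known reaction type is the palladium-catalysed coupling of carbocupration-derived alkenylcopper reagents with alkenyl iodides in the presence of ZnBr2. No ring is closed and no stereocentre is created; the stereogenic elements set are the two alkene geometries, (3'Z) by the syn addition and (1'E) carried over from 8. The step needs regioselective and syn-selective addition to propyne, which the terminal alkyne and the primary alkylcopper in Et2O/Me2S at low temperature should secure. It also needs coupling without alkene isomerisation or ionisation of the C2 aryl ether, which the quaternary C2 (no allylic hydrogen on the iodide side), the silyl mask on the phenol and a temperature not above rt should secure. Excess propyne is purged before the catalyst is added so that no enyne forms.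

Step 11
Reactants: 16 tert-butyldimethyl({(R)-2-methyl-2-[(1E,3Z)-4-methyl-6-(2,6,6-trimethylcyclohex-1-en-1-yl)hexa-1,3-dien-1-yl]chroman-6-yl}oxy)silane
Product: 17 (R)-2-methyl-2-[(1E,3Z)-4-methyl-6-(2,6,6-trimethylcyclohex-1-en-1-yl)hexa-1,3-dien-1-yl]chroman-6-ol
Conditions: Bu4NF (1.1 equiv), AcOH (1.1 equiv), THF, 0 °C, argon
Reagents that add atoms: none
Why: Fluoride-induced cleavage of the aryl silyl ether, buffered with acetic acid so that the air-sensitive chromanol and the tertiary dienyl aryl ether meet neither strong base nor acid; C2 is not involved.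

Compound list
1 | 2,5-dihydroxybenzaldehyde | O=Cc1cc(O)ccc1O | starting material
2 | 5-[(tert-butyldimethylsilyl)oxy]-2-hydroxybenzaldehyde | O=Cc1cc(O[Si](C)(C)C(C)(C)C)ccc1O | intermediate
3 | (E)-4-{5-[(tert-butyldimethylsilyl)oxy]-2-hydroxyphenyl}but-3-en-2-one | CC(=O)/C=C/c1cc(O[Si](C)(C)C(C)(C)C)ccc1O | intermediate
4 | 4-{5-[(tert-butyldimethylsilyl)oxy]-2-hydroxyphenyl}butan-2-one | CC(=O)CCc1cc(O[Si](C)(C)C(C)(C)C)ccc1O | intermediate
5 | 4-[(tert-butyldimethylsilyl)oxy]-2-(3-methylpent-3-en-1-yl)phenol, E/Z mixture | CC=C(C)CCc1cc(O[Si](C)(C)C(C)(C)C)ccc1O | intermediate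
6 | (R)-tert-butyldimethyl[(2-methyl-2-vinylchroman-6-yl)oxy]silane | C=C[C@@]1(C)CCc2cc(O[Si](C)(C)C(C)(C)C)ccc2O1 | intermediate
7 | (R)-6-[(tert-butyldimethylsilyl)oxy]-2-methylchroman-2-carbaldehyde | O=C[C@@]1(C)CCc2cc(O[Si](C)(C)C(C)(C)C)ccc2O1 | intermediate
8 | tert-butyl({(R)-2-[(E)-2-iodovinyl]-2-methylchroman-6-yl}oxy)dimethylsilane | I/C=C/[C@@]1(C)CCc2cc(O[Si](C)(C)C(C)(C)C)ccc2O1 | intermediate
9 | 2-(2,6,6-trimethylcyclohex-1-en-1-yl)acetaldehyde (β-homocyclocitral) | CC1=C(CC=O)C(C)(C)CCC1 | starting material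
10 | 2-(2,6,6-trimethylcyclohex-1-en-1-yl)ethan-1-ol | CC1=C(CCO)C(C)(C)CCC1 | intermediate
11 | 2-(2-bromoethyl)-1,3,3-trimethylcyclohex-1-ene | CC1=C(CCBr)C(C)(C)CCC1 | intermediate
12 | [2-(2,6,6-trimethylcyclohex-1-en-1-yl)ethyl]magnesium bromide | CC1=C(CC[Mg]Br)C(C)(C)CCC1 | intermediate
13 | [2-(2,6,6-trimethylcyclohex-1-en-1-yl)ethyl]copper (MgBr2/Me2S complex) | CC1=C(CC[Cu])C(C)(C)CCC1 | intermediate
14 | [(Z)-2-methyl-4-(2,6,6-trimethylcyclohex-1-en-1-yl)but-1-en-1-yl]copper | CC1=C(CC/C(C)=C\[Cu])C(C)(C)CCC1 | intermediate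
15 | [(Z)-2-methyl-4-(2,6,6-trimethylcyclohex-1-en-1-yl)but-1-en-1-yl]zinc bromide | CC1=C(CC/C(C)=C\[Zn]Br)C(C)(C)CCC1 | intermediate
16 | tert-butyldimethyl({(R)-2-methyl-2-[(1E,3Z)-4-methyl-6-(2,6,6-trimethylcyclohex-1-en-1-yl)hexa-1,3-dien-1-yl]chroman-6-yl}oxy)silane | CC1=C(CC/C(C)=C\C=C\[C@@]2(C)CCc3cc(O[Si](C)(C)C(C)(C)C)ccc3O2)C(C)(C)CCC1 | intermediate
17 | (R)-2-methyl-2-[(1E,3Z)-4-methyl-6-(2,6,6-trimethylcyclohex-1-en-1-yl)hexa-1,3-dien-1-yl]chroman-6-ol | CC1=C(CC/C(C)=C\C=C\[C@@]2(C)CCc3cc(O)ccc3O2)C(C)(C)CCC1 | target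

Total step count: 11. Longest linear sequence: 9 steps (steps 1–7, 10 and 11).

Steps most likely to fail

Step 10. The carbocupration may be incomplete or unselective, unreacted alkyl groups may be transferred in the coupling, and palladium may ionise the tertiary allylic aryl ether in a flask crowded with metal salts. The fallback sets out from 11 and 7 and comes back at 16. The alkenylcopper 14 is generated from 11 as in the route but quenched with I2 at −40 °C to give (Z)-2-(4-iodo-3-methylbut-3-en-1-yl)-1,3,3-trimethylcyclohex-1-ene F1, which is purified. Aldehyde 7 is converted by the boron variant of the Takai olefination (Cl2CHBpin, CrCl2, LiI, THF, rt) into tert-butyldimethyl({(R)-2-methyl-2-[(E)-2-(4,4,5,5-tetramethyl-1,3,2-dioxaborolan-2-yl)vinyl]chroman-6-yl}oxy)silane F2. A Suzuki–Miyaura coupling of the two isolated partners (PdCl2(dppf), aqueous K3PO4, THF, rt) should then give 16 with retention at both alkenes.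

Step 5. The enantioselectivity may be insufficient, the two alkene isomers may not be discriminated alike, or the sense of induction may be misjudged. The fallback sets out from 4 and comes back at 6. A Horner–Wadsworth–Emmons reaction of 4 (triethyl phosphonoacetate, NaH, THF) followed by separation of the (E)-isomer gives ethyl (E)-5-{5-[(tert-butyldimethylsilyl)oxy]-2-hydroxyphenyl}-3-methylpent-2-enoate F3. Reduction with i-Bu2AlH (CH2Cl2, −78 °C) gives 4-[(tert-butyldimethylsilyl)oxy]-2-[(E)-5-hydroxy-3-methylpent-3-en-1-yl]phenol F4. Selective acylation of the primary alcohol (ClCO2Me, pyridine, CH2Cl2, 0 °C) gives (E)-5-{5-[(tert-butyldimethylsilyl)oxy]-2-hydroxyphenyl}-3-methylpent-2-en-1-yl methyl carbonate F5. An asymmetric Tsuji–Trost allylic etherification (Pd2(dba)3·CHCl3, the trans-1,2-diaminocyclohexane bis(2-diphenylphosphinobenzamide) ligand enantiomer that leads to (R), AcOH, CH2Cl2, rt) should then close the ring at the more substituted allyl terminus and give 6.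

Step 7. The hindered aldehyde may react sluggishly, the E/Z ratio may be eroded, or reductive side reactions may intervene. The fallback sets out from 7 and comes back at 8. A Colvin homologation (Me3SiCHN2, n-BuLi, THF, −78 °C → rt) gives tert-butyl{[(R)-2-ethynyl-2-methylchroman-6-yl]oxy}dimethylsilane F6. Syn-hydrozirconation with Cp2Zr(H)Cl (THF, rt), which places zirconium on the terminal carbon, followed by I2 at 0 °C should give 8 as the pure (E)-isomer.

Further compounds
F1 | step 10 | (Z)-2-(4-iodo-3-methylbut-3-en-1-yl)-1,3,3-trimethylcyclohex-1-ene | CC1=C(CC/C(C)=C\I)C(C)(C)CCC1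
F2 | step 10 | tert-butyldimethyl({(R)-2-methyl-2-[(E)-2-(4,4,5,5-tetramethyl-1,3,2-dioxaborolan-2-yl)vinyl]chroman-6-yl}oxy)silane | CC1(C)OB(/C=C/[C@@]2(C)CCc3cc(O[Si](C)(C)C(C)(C)C)ccc3O2)OC1(C)C
F3 | step 5 | ethyl (E)-5-{5-[(tert-butyldimethylsilyl)oxy]-2-hydroxyphenyl}-3-methylpent-2-enoate | CCOC(=O)/C=C(\C)CCc1cc(O[Si](C)(C)C(C)(C)C)ccc1O
F4 | step 5 | 4-[(tert-butyldimethylsilyl)oxy]-2-[(E)-5-hydroxy-3-methylpent-3-en-1-yl]phenol | OC/C=C(\C)CCc1cc(O[Si](C)(C)C(C)(C)C)ccc1O
F5 | step 5 | (E)-5-{5-[(tert-butyldimethylsilyl)oxy]-2-hydroxyphenyl}-3-methylpent-2-en-1-yl methyl carbonate | COC(=O)OC/C=C(\C)CCc1cc(O[Si](C)(C)C(C)(C)C)ccc1O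
F6 | step 7 | tert-butyl{[(R)-2-ethynyl-2-methylchroman-6-yl]oxy}dimethylsilane | C#C[C@@]1(C)CCc2cc(O[Si](C)(C)C(C)(C)C)ccc2O1
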